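The earlier runs and the new flask were computed with made-up constants; the scatter is artificial.

What share of its Sub does the eta flask turn into Prd by 140 min, and what powers of [Cat] and [Sub] does the first rate follow?

| setting | delta | alpha | gamma | theta | eta |
|---|---|---|---|---|---|
| Sub | 120 mM | 120 mM | 180 mM | 120 mM | 60.0 mM |
| Rgt | 360 mM | 1100 mM | 360 mM | 360 mM | 720 mM |
| Cat | 0.240 mM | 0.240 mM | 0.240 mM | 0.480 mM | 0.240 mM |
| time |  |  |  |  | 140 min |

| run | time / min | [Prd] / mM |
|---|---|---|
| delta run | 23 | 39.9 |
| delta run | 47 | 60.7 |
| delta run | 70 | 72.8 |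
| delta run | 93 | 79.7 |
| delta run | 120 | 85.1 |
| delta run | 140 | 86.9 |
| alpha run | 23 | 40.8 |
| alpha run | 47 | 64.0 |
| alpha run | 70 | 75.3 |
| alpha run | 93 | 83.4 |
| alpha run | 120 | 89.4 |
| alpha run | 140 | 93.8 |
| gamma run | 23 | 55.2 |
| gamma run | 47 | 82.1 |
| gamma run | 70 | 97.2 |
| gamma run | 93 | 101.9 |
| gamma run | 120 | 105.2 |
| gamma run | 140 | 106.5 |
| theta run | 23 | 64.6 |
| theta run | 47 | 88.8 |
| theta run | 70 | 100.7 |
| theta run | 93 | 104.0 |
| theta run | 120 | 109.4 |
| theta run | 140 | 111.9 |

(each reading ± 1 mM)

- the power of [Cat] that the first rate follows, about the charge of the delta run; measure it at two percent of Sub made into Prd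
- the power of [Sub] that the first rate follows, about the charge of the delta run; measure it at two percent of Sub made into Prd (one fixed amount of Prd, the same in the runs compared)
- Prd in the eta run at 140 min, as a share of the Sub charged

- Overall: Sub + Rgt -> Prd, with Cat as catalyst.
- Constant volume, constant temperature.
- "The second partner" is Rgt.
- An order is taken over about fifteen percent of the charge, up and down.

Start with two flasks that look nearly the same. Delta and alpha share their Sub and Cat charges and differ in Rgt, 360 mM against 1100 mM. At 23 min they read 39.9 mM and 40.8 mM, yet at 140 min delta has 0.0331 M of Sub left and alpha 0.0262 M.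

Treat Sub as a first-order decay and read one number from each run: ln(Sub charged over Sub left), divided by the time. For delta at 140 min this gives 0.00920 min⁻¹. This is the mean constant, the steady pseudo-first-order constant that lands on the same end reading. Alpha's is 0.0109 min⁻¹, higher than delta's, which restates alpha's higher end reading in another form and does not explain it. Delta's constant fades, from 0.0176 min⁻¹ over the first 23 min to that lower mean over the whole run.

The same early constant serves the powers. Theta's is 1.91 times delta's for twice the Cat, so I take the Cat power as near 1. Gamma's is 0.0159 min⁻¹, which puts my Sub power at 0.757.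

Eta is asked at the same 140 min, so I replace its curve by its mean and assume that the fade is similar. Gamma, 0.0600 M above delta in Sub, has a mean of 0.00640 min⁻¹. Eta stands the same step below delta, so I step up by that difference. Its Rgt lies 0.486 of the way from delta to alpha, so I add that share of alpha's gain. This gives 0.0128 min⁻¹ and a share of 83.4%.

The forecast, reading the stall as “catalyst death rather than equilibrium”, gives 0.96, 0.88 and 82%, with its Sub power above mine and its share below mine.

    Cat + Sub → G + Byp (98.40 M⁻¹ min⁻¹)
    G + Rgt → Prd + Cat (240.0 M⁻¹ min⁻¹)
    2 Rgt → Q (0.1632 M⁻¹ min⁻¹)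
    2 Cat → 2 J (21.48 M⁻¹ min⁻¹)

Eta gives 84.5%, with powers of 1.0 for Cat and 0.91 for Sub. The path that turns two Rgt into Q moves the readings by 19 times the scatter, as a root mean square. Taken back through the mean constant, eta's share means 0.0133 min⁻¹, against my 0.0128 min⁻¹. Used on delta, the mean constant 0.00920 min⁻¹ puts half the Sub at 75.3 min, and delta stood there at 46.1 min.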